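**Retrosynthetic overview**

1. The macrocycle is closed last at the N1–C(=O) lactam bond (active-ester macrolactamisation). Before that, the aryl C8–vinyl bond comes from a Stille coupling with a (Z)-stannylacrylamide that already carries Boc-protected spermidine, and the (Z)-acrylate on C9b from a Still–Gennari olefination of a C9b aldehyde.
2. Enabling feature (dibenzo[b,d]furan numbering): the cyclohexanone (ring C) is a four-carbon C1–C2–C3(=O)–C4 unit laid across the C4a–C9b bond, which is the C2=C3 bond of a benzofuran (rings A and B). C9b bears a carbon that can be a formyl group, and the C3 ketone lies 1,4 to C9b.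
3. Ring C, the quaternary C9b, C4a and the masked ketone therefore come from one enantioselective dearomative Diels–Alder reaction of 5-iodobenzofuran-3-carbaldehyde with 2-(triisopropylsilyloxy)buta-1,3-diene. The resulting silyl enol ether protects the ketone to the end.
4. Ring order: benzene ring A (purchased) → furan ring B (step 1) → carbocycle ring C (step 5) → 20-membered macrolactam (step 11).

Key step: step 5

Assumption: the (S)-configured oxazaborolidinium catalyst is taken to expose the face of the benzofuran aldehyde that leads to 9bS, as its accepted pre-transition-state model predicts for an s-trans α-substituted enal; the (R)-catalyst is the direct substitute if the sense found is the opposite.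

**Route**

Step 1
Reactants: 1 2-hydroxy-5-iodobenzaldehyde; 2 ethyl diazoacetate
Product: 4 ethyl 5-iodo-1-benzofuran-3-carboxylate, via hemiacetal 3 (not isolated)
Conditions: HBF4·OEt2 (10 mol %), CH2Cl2, rt; then conc. H2SO4, rt
Reagents that add atoms: none
Why: The acid-activated aldehyde is attacked by the diazoester and, with loss of N2, the aryl group shifts 1,2 to give the 2-aryl-3-oxopropanoate that the ortho phenol traps as hemiacetal 3, which H2SO4 dehydrates to the aromatic furan (Roskamp-type homologation followed by cyclodehydration, a known one-pot route from salicylaldehydes to benzofuran-3-carboxylates); no stereocentre is formed.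

Step 2
Reactants: 4 ethyl 5-iodo-1-benzofuran-3-carboxylate
Product: 5 (5-iodo-1-benzofuran-3-yl)methanol
Conditions: i-Bu2AlH (2.2 equiv), CH2Cl2, −78 → 0 °C; aq. KNaC4H4O6 work-up
Reagents that add atoms: none
Why: Standard i-Bu2AlH reduction of an aryl ester to the primary alcohol; the aryl iodide and the furan ring are inert at low temperature.

Step 3
Reactants: 5 (5-iodo-1-benzofuran-3-yl)methanol
Product: 6 5-iodo-1-benzofuran-3-carbaldehyde
Conditions: MnO2 (10 equiv), CH2Cl2, rt
Reagents that add atoms: none
Why: MnO2 oxidises the heterobenzylic alcohol to the aldehyde without over-oxidation and leaves the iodide untouched (benzylic/allylic alcohol oxidation).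

Step 4
Reactants: 7 but-3-en-2-one
Product: 8 triisopropyl(buta-1,3-dien-2-yloxy)silane [2-(triisopropylsilyloxy)buta-1,3-diene]
Conditions: i-Pr3SiOTf, Et3N, Et2O, 0 °C → rt
Reagents that add atoms: triisopropylsilyl trifluoromethanesulfonate, CC(C)[Si](OS(=O)(=O)C(F)(F)F)(C(C)C)C(C)C
Why: Soft enolisation of the enone at its methyl group and O-silylation by the silyl triflate gives the cross-conjugated silyl enol ether, the standard preparation of 2-silyloxybutadienes.

Step 5
Reactants: 6 5-iodo-1-benzofuran-3-carbaldehyde; 8 2-(triisopropylsilyloxy)buta-1,3-diene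
Product: 9 (4aR,9bS)-8-iodo-3-(triisopropylsilyloxy)-1,4,4a,9b-tetrahydrodibenzo[b,d]furan-9b-carbaldehyde
Conditions: (S)-3,3-diphenyl-1-(2-methylphenyl)tetrahydro-1H,3H-pyrrolo[1,2-c][1,3,2]oxazaborole (20 mol %), Tf2NH (18 mol %), 8 (3 equiv), CH2Cl2, −78 → −20 °C; Et3N quench, Et3N-deactivated silica
Reagents that add atoms: none
Why: Proposed new method: the oxazaborolidinium cation binds the formyl oxygen of 6 (with the usual formyl C–H···O contact), which lowers the LUMO of the O1–C2=C3–CHO unit so that diene 8 adds across the furan C2=C3 bond in a concerted, asynchronous, normal-demand [4+2] cycloaddition in which the CH2 terminus next to C–OSi bonds first to C2; only the weak furan aromaticity is lost and the benzene ring stays intact. The closest known reactions are the thermal and high-pressure dearomative Diels–Alder additions of 3-acyl- and 3-nitrobenzofurans and -indoles to oxygenated dienes and the oxazaborolidinium-catalysed enantioselective Diels–Alder reactions of α-substituted enals with this same diene; their combination on a heteroaromatic enal is the new element. The one ring closed is the six-membered carbocycle (ring C), formed by intermolecular suprafacial [4+2] annulation onto ring B and not by cyclisation of a tether. C9b is set by the catalyst, whose phenyl group should shield one face of the s-trans enal so that the diene adds to the face giving 9bS, and C4a follows from C9b because suprafacial addition can only give the cis ring fusion (4aR). The step needs regioselectivity, secured by the match of the nucleophilic diene terminus with the electrophilic β-carbon C2 (the "para" rule for 2-oxygenated dienes, which places the masked ketone 1,4 to C9b), chemoselectivity for the C=C bond over 1,2-addition to the bound aldehyde, secured by the bulky silyl group that suppresses silyl transfer (a stepwise Mukaiyama–Michael/ring-closure path would give the same adduct), and face selectivity, secured by the catalyst.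

Step 6
Reactants: 9 (4aR,9bS)-8-iodo-3-(triisopropylsilyloxy)-1,4,4a,9b-tetrahydrodibenzo[b,d]furan-9b-carbaldehyde; 10 methyl 2-[bis(2,2,2-trifluoroethoxy)phosphoryl]acetate
Product: 11 methyl (2Z)-3-[(4aR,9bS)-8-iodo-3-(triisopropylsilyloxy)-1,4,4a,9b-tetrahydrodibenzo[b,d]furan-9b-yl]prop-2-enoate
Conditions: KN(SiMe3)2, 18-crown-6, THF, −78 °C
Reagents that add atoms: none
Why: Still–Gennari variant of the Horner–Wadsworth–Emmons olefination: the bis(trifluoroethyl) phosphonate with a crown-ether-separated potassium counter-ion collapses fast from the kinetically formed adduct and should give the Z-enoate; the aldehyde cannot enolise, the aryl iodide and silyl enol ether are inert, and C9b/C4a are untouched.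

Step 7
Reactants: 12 ethyl (2Z)-3-(tributylstannyl)prop-2-enoate
Product: 13 (2Z)-3-(tributylstannyl)prop-2-enoic acid
Conditions: LiOH·H2O, THF/H2O, 0 °C → rt; cold dilute HCl to pH 4
Reagents that add atoms: lithium hydroxide, [Li+].[OH-]
Why: Saponification of the ethyl ester; the vinyl C–Sn bond and the Z geometry tolerate cold hydroxide, and the work-up is stopped at pH 4 to avoid protodestannylation.

Step 8
Reactants: 13 (2Z)-3-(tributylstannyl)prop-2-enoic acid; 14 tert-butyl N-(4-aminobutyl)-N-[3-(tert-butoxycarbonylamino)propyl]carbamate (N1,N4-bis-Boc-spermidine, N8 free)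
Product: 15 tert-butyl N-[3-(tert-butoxycarbonylamino)propyl]-N-[4-[[(2Z)-3-(tributylstannyl)prop-2-enoyl]amino]butyl]carbamate
Conditions: DCC, HOBt, CH2Cl2, 0 °C → rt
Reagents that add atoms: none
Why: Carbodiimide amide coupling at the only free amine of 14 (the primary N8), both other nitrogens being Boc-protected, so that the stannylacryloyl group ends on the aminobutyl terminus; the Z geometry is retained.

Step 9
Reactants: 11 methyl (2Z)-3-[(4aR,9bS)-8-iodo-3-(triisopropylsilyloxy)-1,4,4a,9b-tetrahydrodibenzo[b,d]furan-9b-yl]prop-2-enoate; 15 the (Z)-stannylacrylamide of bis-Boc-spermidine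
Product: 16 methyl (2Z)-3-[(4aR,9bS)-8-[(1Z)-3-[[4-[(tert-butoxycarbonyl)[3-(tert-butoxycarbonylamino)propyl]amino]butyl]amino]-3-oxoprop-1-en-1-yl]-3-(triisopropylsilyloxy)-1,4,4a,9b-tetrahydrodibenzo[b,d]furan-9b-yl]prop-2-enoate
Conditions: Pd2(dba)3 (5 mol %), AsPh3 (20 mol %), CuI (10 mol %), DMF, rt → 40 °C
Reagents that add atoms: none
Why: Stille cross-coupling of the aryl iodide (zerovalent palladium, with CuI co-catalysis to speed transmetalation of the electron-poor vinylstannane) proceeds with retention of the Z geometry and tolerates the enoate, carbamates and silyl enol ether.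

Step 10
Reactants: 16 the methyl ester from step 9
Product: 17 (2Z)-3-[(4aR,9bS)-8-[(1Z)-3-[[4-[(tert-butoxycarbonyl)[3-(tert-butoxycarbonylamino)propyl]amino]butyl]amino]-3-oxoprop-1-en-1-yl]-3-(triisopropylsilyloxy)-1,4,4a,9b-tetrahydrodibenzo[b,d]furan-9b-yl]prop-2-enoic acid
Conditions: LiOH·H2O, THF/MeOH/H2O, 0 °C → rt; cold dilute HCl to pH 5
Reagents that add atoms: lithium hydroxide, [Li+].[OH-]
Why: Saponification of the unhindered methyl ester; the Boc carbamates, the secondary amide and the bulky triisopropylsilyl enol ether should survive cold LiOH, and the β-carbon of the enoate is too hindered for conjugate addition, so the Z geometry is kept.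

Step 11
Reactants: 17 the carboxylic acid from step 10
Product: 20 the target macrolactam (CNP0159470.1), via seco amino acid 18 (not isolated), via pentafluorophenyl ester 19 (not isolated)
Conditions: TFA/CH2Cl2/H2O (10:10:1), 0 °C → rt, evaporate; then pentafluorophenyl diphenylphosphinate, i-Pr2NEt, DMF (1 mM, slow addition), rt
Reagents that add atoms: none
Why: Acidolysis removes both Boc groups and hydrolyses the silyl enol ether to the C3 ketone, the phosphinate reagent then converts the carboxylate into pentafluorophenyl ester 19, and under high dilution the primary N1 amine, which acylates much faster with active esters than the more hindered secondary N4, closes the 20-membered lactam (macrolactamisation); no stereocentre is touched and the cis ring fusion is locked by C9b.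

**Compound list**

1 | 2-hydroxy-5-iodobenzaldehyde | O=Cc1cc(I)ccc1O | starting material
2 | ethyl diazoacetate | CCOC(=O)C=[N+]=[N-] | starting material
3 | ethyl 2-hydroxy-5-iodo-2,3-dihydro-1-benzofuran-3-carboxylate (hemiacetal, diastereomer mixture, not isolated) | CCOC(=O)C1C(O)Oc2ccc(I)cc21 | intermediate
4 | ethyl 5-iodo-1-benzofuran-3-carboxylate | CCOC(=O)c1coc2ccc(I)cc12 | intermediate
5 | (5-iodo-1-benzofuran-3-yl)methanol | OCc1coc2ccc(I)cc12 | intermediate
6 | 5-iodo-1-benzofuran-3-carbaldehyde | O=Cc1coc2ccc(I)cc12 | intermediate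
7 | but-3-en-2-one | CC(=O)C=C | starting material
8 | triisopropyl(buta-1,3-dien-2-yloxy)silane | C=CC(=C)O[Si](C(C)C)(C(C)C)C(C)C | intermediate
9 | (4aR,9bS)-8-iodo-3-(triisopropylsilyloxy)-1,4,4a,9b-tetrahydrodibenzo[b,d]furan-9b-carbaldehyde | CC(C)[Si](C(C)C)(C(C)C)OC1=CC[C@]2(C=O)c3cc(I)ccc3O[C@@H]2C1 | intermediate
10 | methyl 2-[bis(2,2,2-trifluoroethoxy)phosphoryl]acetate | COC(=O)CP(=O)(OCC(F)(F)F)OCC(F)(F)F | starting material
11 | methyl (2Z)-3-[(4aR,9bS)-8-iodo-3-(triisopropylsilyloxy)-1,4,4a,9b-tetrahydrodibenzo[b,d]furan-9b-yl]prop-2-enoate | CC(C)[Si](C(C)C)(C(C)C)OC1=CC[C@]2(/C=C\C(=O)OC)c3cc(I)ccc3O[C@@H]2C1 | intermediate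
12 | ethyl (2Z)-3-(tributylstannyl)prop-2-enoate | CCCC[Sn](CCCC)(CCCC)/C=C\C(=O)OCC | starting material
13 | (2Z)-3-(tributylstannyl)prop-2-enoic acid | CCCC[Sn](CCCC)(CCCC)/C=C\C(=O)O | intermediate
14 | tert-butyl N-(4-aminobutyl)-N-[3-(tert-butoxycarbonylamino)propyl]carbamate | CC(C)(C)OC(=O)NCCCN(CCCCN)C(=O)OC(C)(C)C | starting material
15 | tert-butyl N-[3-(tert-butoxycarbonylamino)propyl]-N-[4-[[(2Z)-3-(tributylstannyl)prop-2-enoyl]amino]butyl]carbamate | CCCC[Sn](CCCC)(CCCC)/C=C\C(=O)NCCCCN(CCCNC(=O)OC(C)(C)C)C(=O)OC(C)(C)C | intermediate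
16 | methyl (2Z)-3-[(4aR,9bS)-8-[(1Z)-3-[[4-[(tert-butoxycarbonyl)[3-(tert-butoxycarbonylamino)propyl]amino]butyl]amino]-3-oxoprop-1-en-1-yl]-3-(triisopropylsilyloxy)-1,4,4a,9b-tetrahydrodibenzo[b,d]furan-9b-yl]prop-2-enoate | CC(C)[Si](C(C)C)(C(C)C)OC1=CC[C@]2(/C=C\C(=O)OC)c3cc(/C=C\C(=O)NCCCCN(CCCNC(=O)OC(C)(C)C)C(=O)OC(C)(C)C)ccc3O[C@@H]2C1 | intermediate
17 | the corresponding (2Z)-prop-2-enoic acid of 16 | CC(C)[Si](C(C)C)(C(C)C)OC1=CC[C@]2(/C=C\C(=O)O)c3cc(/C=C\C(=O)NCCCCN(CCCNC(=O)OC(C)(C)C)C(=O)OC(C)(C)C)ccc3O[C@@H]2C1 | intermediate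
18 | (2Z)-3-[(4aR,9bS)-8-[(1Z)-3-[[4-[(3-aminopropyl)amino]butyl]amino]-3-oxoprop-1-en-1-yl]-3-oxo-1,2,3,4,4a,9b-hexahydrodibenzo[b,d]furan-9b-yl]prop-2-enoic acid (formed as its bis(trifluoroacetate) salt, not isolated) | O=C1CC[C@]2(/C=C\C(=O)O)c3cc(/C=C\C(=O)NCCCCNCCCN)ccc3O[C@@H]2C1 | intermediate
19 | pentafluorophenyl ester of 18 (not isolated) | O=C1CC[C@]2(/C=C\C(=O)Oc4c(F)c(F)c(F)c(F)c4F)c3cc(/C=C\C(=O)NCCCCNCCCN)ccc3O[C@@H]2C1 | intermediate
20 | CNP0159470.1: (4aR,9bS)-3-oxo-1,2,3,4,4a,9b-hexahydrodibenzo[b,d]furan bridged from C9b to C8 by –(Z)-CH=CH–C(=O)–NH(CH2)3NH(CH2)4NH–C(=O)–(Z)-CH=CH– | O=C1CC[C@]23/C=C\C(=O)NCCCNCCCCNC(=O)/C=C\c4ccc(c2c4)O[C@@H]3C1 | target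

**Step count and risks**

Total steps: 11. Longest linear sequence: 8 steps (1, 2, 3, 5, 6, 9, 10, 11); step 4 and steps 7–8 are side branches.

Most likely to fail:

1. Step 5 (Proposed new method). The aromatic dienophile may be too unreactive toward the chiral Lewis acid at the low temperature that face selectivity needs, or the silyl enol terminus may add 1,2 to the bound aldehyde, so that the cycloaddition stalls or loses facial control. The fallback uses known chemistry, sets out from 6 (with 8) and returns at 9. The cycloaddition is run without asymmetric induction under the established high-pressure conditions for 3-carbonyl benzofurans (ZnCl2, CH2Cl2, 1.2 GPa, rt), which should give 9 as the racemate, that is, together with its mirror image ent-9 F1. The enantiomers are separated by preparative chromatography on a chiral stationary phase (amylose tris(3,5-dimethylphenylcarbamate), CO2/i-PrOH). The (4aR,9bS) enantiomer 9, assigned by anomalous-dispersion X-ray analysis with the iodine atom, re-enters the route at step 6.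

2. Step 11. The unprotected secondary N4 amine may compete for the active ester (16-membered lactam), the seco acid may oligomerise, or the activated acrylate may isomerise from Z to E. The fallback sets out from 18 and returns at 20, with N4 protected before ring closure. Salt 18 with CF3CO2Et, Et3N, MeOH at 0 °C, which acylates primary amines selectively, should give the N1-trifluoroacetamide F2. Boc2O/Et3N then gives the N1-trifluoroacetyl-N4-Boc acid F3. K2CO3 in MeOH/H2O cleaves the trifluoroacetamide to the N4-Boc seco amino acid F4. The same high-dilution lactamisation with pentafluorophenyl diphenylphosphinate, through the pentafluorophenyl ester F5, gives the N4-Boc macrolactam F6. TFA/CH2Cl2 removes the Boc group to give 20.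

3. Step 6. Addition of the phosphonate anion to the fully substituted, neopentyl aldehyde may be slow, and warming would erode the Z selectivity. The fallback sets out from 9 and returns at 11, and takes the Z geometry from an alkyne instead of an olefination. Ohira–Bestmann homologation of 9 (dimethyl (1-diazo-2-oxopropyl)phosphonate, K2CO3, MeOH, 0 °C → rt; well suited to a non-enolisable aldehyde) gives (4aR,9bS)-9b-ethynyl-8-iodo-3-(triisopropylsilyloxy)-1,4,4a,9b-tetrahydrodibenzo[b,d]furan F7. LiN(SiMe3)2, THF, −78 °C, then ClCO2Me gives the methyl alkynoate F8. Semihydrogenation (H2, Pd/CaCO3 poisoned with Pb(OAc)2, quinoline, EtOAc) adds hydrogen syn and should deliver the Z-enoate 11.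

**Further compounds**

F1 | step 5 | (4aS,9bR)-8-iodo-3-(triisopropylsilyloxy)-1,4,4a,9b-tetrahydrodibenzo[b,d]furan-9b-carbaldehyde (ent-9) | CC(C)[Si](C(C)C)(C(C)C)OC1=CC[C@@]2(C=O)c3cc(I)ccc3O[C@H]2C1
F2 | step 11 | N1-trifluoroacetyl derivative of seco amino acid 18 | O=C1CC[C@]2(/C=C\C(=O)O)c3cc(/C=C\C(=O)NCCCCNCCCNC(=O)C(F)(F)F)ccc3O[C@@H]2C1
F3 | step 11 | N1-trifluoroacetyl-N4-Boc derivative of 18 | O=C1CC[C@]2(/C=C\C(=O)O)c3cc(/C=C\C(=O)NCCCCN(CCCNC(=O)C(F)(F)F)C(=O)OC(C)(C)C)ccc3O[C@@H]2C1
F4 | step 11 | N4-Boc seco amino acid | O=C1CC[C@]2(/C=C\C(=O)O)c3cc(/C=C\C(=O)NCCCCN(CCCN)C(=O)OC(C)(C)C)ccc3O[C@@H]2C1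
F5 | step 11 | pentafluorophenyl ester of F4 | O=C1CC[C@]2(/C=C\C(=O)Oc4c(F)c(F)c(F)c(F)c4F)c3cc(/C=C\C(=O)NCCCCN(CCCN)C(=O)OC(C)(C)C)ccc3O[C@@H]2C1
F6 | step 11 | N4-Boc derivative of macrolactam 20 | O=C1CC[C@]23/C=C\C(=O)NCCCN(C(=O)OC(C)(C)C)CCCCNC(=O)/C=C\c4ccc(c2c4)O[C@@H]3C1
F7 | step 6 | (4aR,9bS)-9b-ethynyl-8-iodo-3-(triisopropylsilyloxy)-1,4,4a,9b-tetrahydrodibenzo[b,d]furan | CC(C)[Si](C(C)C)(C(C)C)OC1=CC[C@]2(C#C)c3cc(I)ccc3O[C@@H]2C1
F8 | step 6 | methyl 3-[(4aR,9bS)-8-iodo-3-(triisopropylsilyloxy)-1,4,4a,9b-tetrahydrodibenzo[b,d]furan-9b-yl]prop-2-ynoate | CC(C)[Si](C(C)C)(C(C)C)OC1=CC[C@]2(C#CC(=O)OC)c3cc(I)ccc3O[C@@H]2C1
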